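The north-east run is my ground: X fed over 2.5 h, and by 8.00 h Z stands at 14% with Q at 77%.

| flask | Q | X | D | remark | time |
|---|---|---|---|---|---|
| north-east | 0.050 M | 0.90 equiv (fed, over 2.5 h) | 7.7 mol% | run made earlier |  |
| zeta | 0.050 M | 0.800 equiv (fed, over 2.5 h) | 7.7 mol% |  | 15 h |
| alpha | 0.050 M | 1.20 equiv | 7.7 mol% | everything together at the start | 5.0 h |

- north-east (time / h: Z / %, Q / %): 0.667: 0, 101; 1.00: 0, 99; 2.00: 3, 92; 4.00: 7, 89; 8.00: 14, 77

(readings scatter by 1.5 percentage points)

- in percentages every species weighs as the Q in it: one E counts as two
- the numbers in the tables scatter with a standard deviation of 1.5 percentage points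
- steps under discussion: X + G <-> Z + J; D -> 2 J; Q + J -> G; 2 G -> E

- which one finishes higher in amount of Z, in percent of the Q charged ("neither" within 2 percentage points) (zeta / alpha / neither)
- amount of Z at the end, in percent of the Q charged, zeta
- amount of Z at the end, in percent of the Q charged, alpha

My first estimate freezes the rate. The share of the X charge turned into Z by 8.00 h is

f = Z / X charged = 15.6%

A steady feed puts X in the flask, on average, from half the feed time onward, which gives a frozen rate of 0.0230 h⁻¹ on the X charge. Zeta then reaches Z of 25.3% and alpha, with X there from the start, Z of 13.8%.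

The objection is that D decays. In north-east by 8.00 h, Q lost minus Z reads as E, 9.00%, and two J per D cap E at 15.4%, so as a reading

kd = ln(cap / (cap − E)) / t = 0.110 h⁻¹

If radicals leave by G meeting G and by no other way, [G] follows the square root of [D], with neither Q nor X in it. So I count hours weighted by that root, τ, which gives 5.27 h for north-east.

The next objection is that X is used up as it goes, so the share left falls exponentially:

b = −ln(share of X left) / τ = 0.0321 h⁻¹

I carry this b, the share of the standing X that turns to Z per hour while D is fresh: a pseudo-first-order constant in X.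

Zeta: τ = 9.01 h, so Z = 20.1%

Alpha: τ = 4.37 h, so Z = 15.7%

One last doubt: b rests on a single Z reading with scatter 1.5 percentage points. But while b·τ is small, zeta over alpha is charge times τ, 1.37, with b cancelled, so I keep zeta ahead.

The forecast says zeta, with 19.5% for zeta and 15% for alpha, each a little under my figure: “Zeta's longer time outweighs alpha's extra X and early start”.

    X + G ⇌ Z + J (K = 4.10, k = 1.70 × 10⁵ M⁻¹ h⁻¹)
    D → 2 J (k = 0.110 h⁻¹)
    Q + J → G (k = 2.20 × 10⁵ M⁻¹ h⁻¹)
    2 G → E (k = 3.00 × 10⁶ M⁻¹ s⁻¹)

The flasks give Z of 20.3% for zeta and 16.0% for alpha, so zeta finishes higher, and b over alpha's τ leaves 86.9% of alpha's X charge, where alpha holds 87% of it after 5.00 h. In alpha at 2.19 h, J falls back at 0.017 of the rate at which it goes on. The same b on the neighbour of alpha charged with 3.00 equiv of X gives Z of 39.3%, and that flask ends with Z at 38.7%.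

The data come from a simulation from invented constants; noise was put on by code.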